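Read the dusk run first; it shows where J goes.

| flask | X | J | remark | time |
|---|---|---|---|---|
| summer | 17 mM | 1.5 equiv | run made earlier |  |
| dusk | 17 mM | 0.75 equiv | run made earlier |  |
| spring | 17 mM | 3 equiv | run made earlier |  |
| winter | 34 mM | 1.5 equiv | run made earlier |  |
| Friday's | 17 mM | 1.50 equiv (fed, over 5.00 min) | a stirred flask in which J is dosed at a steady rate over 5.00 min without added volume, worked up at 5.0 min | 5.0 min |
| Monday's | 17 mM (fed, over 5.00 min) | 1.50 equiv | all but X at the start; X goes in evenly over 5.00 min, the run ends at 5.0 min | 5.0 min |
| Saturday's | 17 mM | 1.50 equiv | a single well-mixed tank run continuously and read at steady state, 5.0 min in it on average |  |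
| Tuesday's | 17 mM | 1.50 equiv | everything together in a closed stirred flask, run for 5.0 min | 5.0 min |

| run | time / min | D / % | X / % |
|---|---|---|---|
| summer | 0.500 | 47.2 | 14.5 |
| summer | 1.00 | 65.4 | 11.3 |
| summer | 1.50 | 73.9 | 10.2 |
| summer | 2.00 | 78.2 | 8.4 |
| summer | 2.50 | 80.7 | 8.3 |
| summer | 3.00 | 82.5 | 8.0 |
| dusk | 0.333 | 19.0 | 18.7 |
| dusk | 0.500 | 25.2 | 17.9 |
| dusk | 0.833 | 32.9 | 17.0 |
| dusk | 1.33 | 40.1 | 15.6 |
| dusk | 2.50 | 46.0 | 15.1 |
| dusk | 4.00 | 47.4 | 14.4 |
| spring | 0.250 | 54.0 | 13.8 |
| spring | 0.833 | 93.1 | 4.4 |
| spring | 1.33 | 98.6 | 0.6 |
| spring | 2.00 | 99.4 | 0 |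
| spring | 3.00 | 100.3 | 0 |
| spring | 4.00 | 100.1 | 0.3 |
| winter | 0.833 | 74.3 | 6.9 |
| winter | 1.50 | 85.7 | 4.8 |
| winter | 2.50 | 91.6 | 4.0 |
| winter | 3.00 | 92.6 | 3.6 |
| winter | 4.00 | 93.7 | 2.7 |

(standard deviation of a reading: 0.3 percentage points)

- the stated concentrations are those of everything mixed, before any reaction; amounts are the same in each set-up
- the numbers in the tables scatter by 0.3 percentage points (one standard deviation)
- the feed brings no volume worth counting
- the earlier runs were made in a closed, stirred flask

- the set-up with the highest amount of D at the outlet or at the end, in percent of the X put in ("none" if the first two lie within 2 percentage points) (Friday's / Monday's / Saturday's / Tuesday's / none)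
- amount of D at the outlet or at the end, in percent of the X put in, Friday's
- amount of D at the outlet or at the end, in percent of the X put in, Monday's
- amount of D at the outlet or at the end, in percent of the X put in, Saturday's
- amount of D at the outlet or at the end, in percent of the X put in, Tuesday's

In the dusk run D levelled at 47.4% while 14.4% of X stood free, so J was being lost to something else. J was charged at 0.75 equiv, so about 63.2% of it became D. I took that share as a split between two rates. The capture ratio ρ, a selectivity factor, is the rate at which J forms D over the rate at which J is lost otherwise. Read over the dusk run, it was 1.72. I set that against the reading of 17.0% free X at 0.833 min, which is c(X) = 2.89 mM. That gave the capture constant ρ/c(X), 0.594 mM⁻¹.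

In the summer run ρ drifted. It was 1.46 at 0.500 min and 0.808 at 3.00 min. At that last reading 9.50% of the X stood in neither column. The spring run reached 100.3% of D, so I read that missing part as a reserve that returns X.

Here is what I expected you to find. Tuesday's flask is charged like the summer run, where D gained 1.8 percentage points in the last step, so I put it above 82.5%. In Friday's flask J met X from the start, but the feed ran to 5.00 min, and the flask is worked up at 5.0 min, so J still unreacted then adds nothing to the D read. In Monday's flask c(X) began at zero, and ρ with it, so do not start X into standing J. I put Saturday's tank, with its one c(X), below Friday's flask. My order was Tuesday's, Friday's, Saturday's, Monday's.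

The forecast named Tuesday's, with 68% for Friday's, 42% for Monday's, 60% for Saturday's and 85.5% for Tuesday's, and it said “dosed J stays low”.

The flasks gave 73.0% in Friday's, 42.7% in Monday's, 65.7% in Saturday's and 84.4% in Tuesday's, so Tuesday's was best.

    2 X ⇌ L, settled at all times (K = 520 L mol⁻¹)
    X + J → D (k = 4.80 L mol⁻¹ s⁻¹)
    J → G (k = 0.00860 s⁻¹)

Friday's flask ended with free X at 9.85%, so the capture constant gives ρ = 0.995. Friday's flask kept 18% of its J. The neighbouring flask had X raised to 29 mM, with equivalents and time as in Friday's. Free X there ended at 6.40%, which is c(X) = 1.86 mM, so the capture constant gives ρ = 1.10, higher than in Friday's flask. That neighbour kept 17% of its J and gave 81.2% of D, more than the 73.0% of Friday's flask.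

The runs are calculated from invented constants; the scatter is artificial.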